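## Retrosynthetic overview

1. Target ⇐ (mild removal of an aryl acetate and a tertiary trifluoroacetate) ⇐ transannular bromonium-induced diene cyclisation (C6–Br and C2–C7 bonds, exocyclic alkene by proton loss) of a 19-membered macrolide.
2. 19-membered macrolide ⇐ photochemical bromine-atom-transfer radical macrocyclisation: an allylic C8 bromide adds across the vinyl carbinol of a linalool unit, forming C8–C9 and the C10–Br/C11–OH bromohydrin in one step.
3. Seco ester ⇐ C14–O ester of 4-acetoxy-3-geranylbenzoic acid with a linalool-derived 3,6-diol; the C8 bromide comes from allylic oxidation and Appel bromination.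
4. Diol ⇐ Schenck ene photo-oxygenation of (S)-linalool (supplies C9–C16 and the C11 centre); acid ⇐ ortho C-geranylation of methyl 4-hydroxybenzoate.
5. Ring order: arene (bought) → 19-membered macrolactone → cyclohexane, which contracts the large ring to the 15-membered lactone. Stereocentres: C11 bought; C14 in the photo-oxygenation; C10 in the radical step; C2, C6, C7 in the transannular step.

Assumption: diterpene numbering C1 (benzylic CH2) to C16 (=CH2 of the isopropenyl group) is used for all intermediates, and (S)-(+)-linalool is taken as the commercial natural product of high enantiomeric purity.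

## Route

Step 1
Reactants: 1 methyl 4-hydroxybenzoate; 2 geranyl bromide, (2E)-1-bromo-3,7-dimethylocta-2,6-diene
Product: 3 methyl 3-[(2E)-3,7-dimethylocta-2,6-dien-1-yl]-4-hydroxybenzoate
Conditions: NaH, toluene, 0 °C → rt
Reagents that add atoms: none
Why: Ortho C-alkylation of the sodium phenoxide as a tight ion pair in a non-polar solvent (SN2 at the primary allylic bromide) is the standard entry to 3-prenylated 4-hydroxybenzoates and keeps the 2E geometry; no stereocentre is formed.

Step 2
Reactants: 3 methyl 3-[(2E)-3,7-dimethylocta-2,6-dien-1-yl]-4-hydroxybenzoate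
Product: 4 3-[(2E)-3,7-dimethylocta-2,6-dien-1-yl]-4-hydroxybenzoic acid
Conditions: NaOH, MeOH/H2O, 60 °C; then aq. HCl
Reagents that add atoms: sodium hydroxide, [Na+].[OH-]
Why: Ordinary ester saponification; the diene side chain and the phenol are inert to aqueous base.

Step 3
Reactants: 4 3-[(2E)-3,7-dimethylocta-2,6-dien-1-yl]-4-hydroxybenzoic acid
Product: 5 4-acetoxy-3-[(2E)-3,7-dimethylocta-2,6-dien-1-yl]benzoic acid
Conditions: Ac2O, pyridine, rt; then H2O
Reagents that add atoms: acetic anhydride, CC(=O)OC(C)=O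
Why: O-Acetylation masks the phenol, which would otherwise be acylated in step 5 and would leave the arene open to bromination in step 10; the mixed anhydride formed at the acid is hydrolysed in the aqueous work-up.

Step 4
Reactants: 6 (S)-(+)-linalool, (3S)-3,7-dimethylocta-1,6-dien-3-ol
Product: 8 (3S,6S)-3,7-dimethylocta-1,7-diene-3,6-diol, via allylic hydroperoxide 7 (not isolated)
Conditions: O2, tetraphenylporphyrin (1 mol%), white LEDs, CH2Cl2, 0 °C; then PPh3, rt; chromatography
Reagents that add atoms: oxygen, O=O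
Why: Schenck ene reaction of singlet oxygen at the trisubstituted alkene (the vinyl group is inert) puts oxygen on C6 and shifts the double bond into the isopropenyl position, and PPh3 reduces the hydroperoxide; the C3 centre is untouched but gives no useful bias at the remote C6, so the 6S isomer is separated from its C6 epimer and from the tertiary regioisomer.

Step 5
Reactants: 5 4-acetoxy-3-[(2E)-3,7-dimethylocta-2,6-dien-1-yl]benzoic acid; 8 (3S,6S)-3,7-dimethylocta-1,7-diene-3,6-diol
Product: 9 (3S,6S)-6-hydroxy-2,6-dimethylocta-1,7-dien-3-yl 4-acetoxy-3-[(2E)-3,7-dimethylocta-2,6-dien-1-yl]benzoate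
Conditions: DCC, DMAP (cat.), CH2Cl2, 0 °C → rt
Reagents that add atoms: none
Why: Steglich esterification acylates only the secondary allylic alcohol (the tertiary carbinol is too hindered) and does so with retention, so C14 keeps the S configuration of 8.

Step 6
Reactants: 9 (3S,6S)-6-hydroxy-2,6-dimethylocta-1,7-dien-3-yl 4-acetoxy-3-[(2E)-3,7-dimethylocta-2,6-dien-1-yl]benzoate
Product: 10 (3S,6S)-6-hydroxy-2,6-dimethylocta-1,7-dien-3-yl 4-acetoxy-3-[(2E,6E)-8-hydroxy-3,7-dimethylocta-2,6-dien-1-yl]benzoate
Conditions: SeO2 (cat.), t-BuOOH, salicylic acid (cat.), CH2Cl2, rt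
Reagents that add atoms: tert-butyl hydroperoxide, CC(C)(C)OO
Why: SeO2-catalysed allylic oxidation (ene reaction, then [2,3] shift) goes to the E-methyl group of the terminal trisubstituted alkene, the most reactive and least hindered site, and gives the E allylic alcohol; no stereocentre is touched.

Step 7
Reactants: 10 (3S,6S)-6-hydroxy-2,6-dimethylocta-1,7-dien-3-yl 4-acetoxy-3-[(2E,6E)-8-hydroxy-3,7-dimethylocta-2,6-dien-1-yl]benzoate
Product: 11 (3S,6S)-6-hydroxy-2,6-dimethylocta-1,7-dien-3-yl 4-acetoxy-3-[(2E,6E)-8-bromo-3,7-dimethylocta-2,6-dien-1-yl]benzoate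
Conditions: CBr4, PPh3, CH2Cl2, −20 °C
Reagents that add atoms: carbon tetrabromide, BrC(Br)(Br)Br
Why: Appel bromination converts only the primary allylic alcohol (SN2, E geometry kept) and leaves the hindered tertiary alcohol and both esters alone.

Step 8
Reactants: 11 (3S,6S)-6-hydroxy-2,6-dimethylocta-1,7-dien-3-yl 4-acetoxy-3-[(2E,6E)-8-bromo-3,7-dimethylocta-2,6-dien-1-yl]benzoate
Product: 12 (2E,6E,10R,11S,14S)-10-bromo-11-hydroxy 19-membered macrolide (4'-acetate; 14-isopropenyl; ring = C1 to C14 chain closed through O–CO–aryl)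
Conditions: [Cu(dap)2]Cl (5 mol%; dap = 2,9-bis(4-methoxyphenyl)-1,10-phenanthroline), 530 nm LEDs, degassed MeCN/1,2-dichloroethane (1:1), 2 mM, 25 °C
Reagents that add atoms: none
Why: Proposed new method: green-light excitation of [Cu(dap)2]Cl gives a strongly reducing monovalent-copper excited state that abstracts bromine from the weak allylic C8–Br bond, the 2-methylallyl-type radical (E geometry held, reacting at its primary terminus) adds at high dilution to the unsubstituted CH2 of the vinyl carbinol to close the 19-membered ring, and the secondary C10 radical takes bromine back from the divalent-copper bromide anti to the C11–O bond of the extended in-ring conformer (C9 anti to C12), which is predicted to give 10R; the step is irreversible because a strong secondary C–Br bond replaces a weak allylic one, and the closest known reaction type is the copper- or iridium-photocatalysed atom-transfer radical addition (Kharasch addition) of activated alkyl bromides to terminal alkenes and atom-transfer radical macrocyclisation.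

Step 9
Reactants: 12 (2E,6E,10R,11S,14S)-10-bromo-11-hydroxy 19-membered macrolide
Product: 13 11-O-trifluoroacetate of macrolide 12
Conditions: (CF3CO)2O, pyridine, CH2Cl2, 0 °C
Reagents that add atoms: trifluoroacetic anhydride, O=C(OC(=O)C(F)(F)F)C(F)(F)F
Why: Trifluoroacetylation reaches even the hindered tertiary alcohol, and the non-nucleophilic ester stops the C11 oxygen from trapping the C7 cation as a tetrahydropyran in step 10 while remaining removable without base.

Step 10
Reactants: 13 11-O-trifluoroacetate of macrolide 12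
Product: 15 bromophycolide E, via protected bromocyclohexane macrolide 14 (not isolated)
Conditions: Et2SBr·SbBrCl5 (1.1 equiv), MeNO2, −25 °C, 5 min; then NH4OAc, MeOH, 35 °C
Reagents that add atoms: bromodiethylsulfonium bromopentachloroantimonate, CC[S+](Br)CC.Br[Sb-](Cl)(Cl)(Cl)(Cl)Cl
Why: Bromonium-induced cation–olefin cyclisation in which Br+ adds to the 6,7-alkene and the 2,3-alkene closes the six-membered ring through a chair transition state (the E,E geometry puts Br, the C7 methyl and the C2 benzyl group on one face and C8 on the other), the face being chosen transannularly by the C10, C11 and C14 centres of the macrocycle, after which loss of a C3-methyl proton gives the exocyclic alkene and neutral methanolysis removes acetate and trifluoroacetate without closing the bromohydrin to an epoxide.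

## Compound list

1 | methyl 4-hydroxybenzoate | COC(=O)c1ccc(O)cc1 | starting material
2 | geranyl bromide, (2E)-1-bromo-3,7-dimethylocta-2,6-diene | CC(C)=CCC/C(C)=C/CBr | starting material
3 | methyl 3-[(2E)-3,7-dimethylocta-2,6-dien-1-yl]-4-hydroxybenzoate | CC(C)=CCC/C(C)=C/Cc1cc(ccc1O)C(=O)OC | intermediate
4 | 3-[(2E)-3,7-dimethylocta-2,6-dien-1-yl]-4-hydroxybenzoic acid | CC(C)=CCC/C(C)=C/Cc1cc(ccc1O)C(=O)O | intermediate
5 | 4-acetoxy-3-[(2E)-3,7-dimethylocta-2,6-dien-1-yl]benzoic acid | CC(C)=CCC/C(C)=C/Cc1cc(ccc1OC(C)=O)C(=O)O | intermediate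
6 | (S)-(+)-linalool, (3S)-3,7-dimethylocta-1,6-dien-3-ol | CC(C)=CCC[C@](C)(O)C=C | starting material
7 | (3S,6S)-6-hydroperoxy-3,7-dimethylocta-1,7-dien-3-ol | C=C(C)[C@@H](OO)CC[C@](C)(O)C=C | intermediate
8 | (3S,6S)-3,7-dimethylocta-1,7-diene-3,6-diol | C=C(C)[C@@H](O)CC[C@](C)(O)C=C | intermediate
9 | (3S,6S)-6-hydroxy-2,6-dimethylocta-1,7-dien-3-yl 4-acetoxy-3-[(2E)-3,7-dimethylocta-2,6-dien-1-yl]benzoate | C=C(C)[C@H](CC[C@](C)(O)C=C)OC(=O)c1ccc(OC(C)=O)c(C/C=C(C)/CCC=C(C)C)c1 | intermediate
10 | (3S,6S)-6-hydroxy-2,6-dimethylocta-1,7-dien-3-yl 4-acetoxy-3-[(2E,6E)-8-hydroxy-3,7-dimethylocta-2,6-dien-1-yl]benzoate | C=C(C)[C@H](CC[C@](C)(O)C=C)OC(=O)c1ccc(OC(C)=O)c(C/C=C(C)/CC/C=C(C)/CO)c1 | intermediate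
11 | (3S,6S)-6-hydroxy-2,6-dimethylocta-1,7-dien-3-yl 4-acetoxy-3-[(2E,6E)-8-bromo-3,7-dimethylocta-2,6-dien-1-yl]benzoate | C=C(C)[C@H](CC[C@](C)(O)C=C)OC(=O)c1ccc(OC(C)=O)c(C/C=C(C)/CC/C=C(C)/CBr)c1 | intermediate
12 | 19-membered macrolide: 4-acetoxybenzoate whose ring carbon 3 carries C1 and whose carboxyl is esterified by the C14 oxygen; chain C1H2–C2H=C3(Me)–C4H2–C5H2–C6H=C7(Me)–C8H2–C9H2–C10HBr–C11(Me)(OH)–C12H2–C13H2–C14H(isopropenyl)–O; 2E,6E,10R,11S,14S | C=C(C)[C@@H]1CC[C@](C)(O)[C@H](Br)CC/C(C)=C/CC/C(C)=C/Cc2cc(ccc2OC(C)=O)C(=O)O1 | intermediate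
13 | macrolide 12 with the C11 hydroxyl as its trifluoroacetate; 2E,6E,10R,11S,14S | C=C(C)[C@@H]1CC[C@](C)(OC(=O)C(F)(F)F)[C@H](Br)CC/C(C)=C/CC/C(C)=C/Cc2cc(ccc2OC(C)=O)C(=O)O1 | intermediate
14 | bromophycolide E as its phenol acetate and C11 trifluoroacetate; 15-membered lactone fused to the 6-bromo-7-methyl-3-methylenecyclohexane; 2R,6S,7S,10R,11S,14S | C=C(C)[C@@H]1CC[C@](C)(OC(=O)C(F)(F)F)[C@H](Br)CC[C@@]2(C)[C@H](Cc3cc(ccc3OC(C)=O)C(=O)O1)C(=C)CC[C@@H]2Br | intermediate
15 | bromophycolide E; 2R,6S,7S,10R,11S,14S | C=C(C)[C@@H]1CC[C@](C)(O)[C@H](Br)CC[C@@]2(C)[C@H](Cc3cc(ccc3O)C(=O)O1)C(=C)CC[C@@H]2Br | target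

## Step count and risk

Total step count: 10. Longest linear sequence: 9 steps (1, 2, 3, 5, 6, 7, 8, 9, 10); step 4 is a one-step branch from 6.

The three steps most likely to fail:

**Step 8 (proposed new method).** An allyl radical adds slowly to an unactivated alkene, so macrocyclisation competes with reduction and dimerisation. The isopropenyl CH2 is a second terminal acceptor and would give a 16-membered ring; this regioisomer could take a large share of the material. The 10R/10S ratio rests only on a conformational argument and may be modest.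
Fallback, known chemistry only; it sets out from compound 9 and comes back to the route at compound 12. Tsuji–Wacker oxidation of the monosubstituted vinyl group of 9 (PdCl2, CuCl, O2, DMF/H2O) gives methyl ketone F1. SeO2/t-BuOOH and then CBr4/PPh3 give allylic alcohol F2 and allylic bromide F3. LiN(SiMe3)2 at high dilution closes the 19-membered ring by C-alkylation of the only possible (methyl) enolate and gives macrocyclic hydroxy ketone F4. Zn(BH4)2 reduces the ketone under chelation control, with hydride coming from the methyl side of the five-membered zinc chelate, to the 10R,11S diol F5. PPh3/DIAD closes the trans-epoxide F6 with inversion at C10, and Li2NiBr4 opens it at the secondary carbon with a second inversion to give 12.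

**Step 10.** Proton loss can give endocyclic alkene isomers instead of the exocyclic one. The reagent can also brominate the new exocyclic alkene or the isopropenyl group, and the facial selectivity set by the macrocycle is not assured.
Fallback; it sets out from compound 13 and comes back to the route at compound 14. Hg(OSO2CF3)2·PhNMe2 in MeNO2 at −20 °C, then aqueous NaBr, performs the same chair cyclisation with a milder electrophile and gives the equatorial C6 organomercurial F7. Br2/LiBr/pyridine in the dark under O2 then replaces mercury by bromine with retention to give 14, which is deprotected as in step 10.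

**Step 4.** The ene reaction gives two regioisomers, and the secondary hydroperoxide forms as a roughly 1:1 mixture at C6. At best a quarter of the linalool ends up as 8, and the epimers are hard to separate.
Fallback; it sets out from compound 6 and comes back to the route at compound 9. The 6R diol F8, formed beside 8 in the same photo-oxygenation, is kept and esterified with acid 5 under Mitsunobu conditions (PPh3, DIAD, THF). This inverts C6 and gives the same ester 9, so both epimers are used.

## Further compounds

F1 | step 8 | methyl ketone, (3S,6S)-6-hydroxy-2,6-dimethyl-7-oxooct-1-en-3-yl 4-acetoxy-3-[(2E)-3,7-dimethylocta-2,6-dien-1-yl]benzoate | C=C(C)[C@H](CC[C@](C)(O)C(C)=O)OC(=O)c1ccc(OC(C)=O)c(C/C=C(C)/CCC=C(C)C)c1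
F2 | step 8 | allylic alcohol, (3S,6S)-6-hydroxy-2,6-dimethyl-7-oxooct-1-en-3-yl 4-acetoxy-3-[(2E,6E)-8-hydroxy-3,7-dimethylocta-2,6-dien-1-yl]benzoate | C=C(C)[C@H](CC[C@](C)(O)C(C)=O)OC(=O)c1ccc(OC(C)=O)c(C/C=C(C)/CC/C=C(C)/CO)c1
F3 | step 8 | allylic bromide, (3S,6S)-6-hydroxy-2,6-dimethyl-7-oxooct-1-en-3-yl 4-acetoxy-3-[(2E,6E)-8-bromo-3,7-dimethylocta-2,6-dien-1-yl]benzoate | C=C(C)[C@H](CC[C@](C)(O)C(C)=O)OC(=O)c1ccc(OC(C)=O)c(C/C=C(C)/CC/C=C(C)/CBr)c1
F4 | step 8 | macrocyclic hydroxy ketone, macrolide 12 with C10 as a ketone (2E,6E,11S,14S) | C=C(C)[C@@H]1CC[C@](C)(O)C(=O)CC/C(C)=C/CC/C(C)=C/Cc2cc(ccc2OC(C)=O)C(=O)O1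
F5 | step 8 | diol, macrolide 12 with OH in place of Br at C10 (2E,6E,10R,11S,14S) | C=C(C)[C@@H]1CC[C@](C)(O)[C@H](O)CC/C(C)=C/CC/C(C)=C/Cc2cc(ccc2OC(C)=O)C(=O)O1
F6 | step 8 | trans-epoxide, macrolide with a 10,11-epoxide (2E,6E,10S,11S,14S) | C=C(C)[C@@H]1CC[C@]2(C)O[C@H]2CC/C(C)=C/CC/C(C)=C/Cc3cc(ccc3OC(C)=O)C(=O)O1
F7 | step 10 | C6 organomercurial, compound 14 with HgBr in place of the C6 bromine | C=C(C)[C@@H]1CC[C@](C)(OC(=O)C(F)(F)F)[C@H](Br)CC[C@@]2(C)[C@H](Cc3cc(ccc3OC(C)=O)C(=O)O1)C(=C)CC[C@@H]2[Hg]Br
F8 | step 4 | (3S,6R)-3,7-dimethylocta-1,7-diene-3,6-diol | C=C(C)[C@H](O)CC[C@](C)(O)C=C
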